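A direct plan would set C2 and C3 on an open chain by an auxiliary-controlled syn-aldol (carbinol A1), invert the carbinol with the ring A phenol in a Mitsunobu etherification, cleave the auxiliary (acid A2), close ring C by Friedel–Crafts acylation (chromanone A3) and debenzylate. Its weakest steps would be:
- the Mitsunobu inversion: the carbinol carbon is benzylic to a ring with ortho and para oxygen donors and can ionise or eliminate, so C2, made syn first and then inverted, would be left to chance;
- the Friedel–Crafts closure of ring C: it would be run on the most advanced chiral material, which holds an acid-labile benzylic aryl ether and forms an α-methoxy acylium ion that can lose CO;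
- the auxiliary and benzyl ether steps: loading, cleavage, protection and hydrogenolysis would be four operations with no gain in skeleton.

**New plan**
The retrosynthesis cuts the O–CH3 bonds at O2′ and O5′ (para on ring B, so the hydroquinone comes from a para-dimethoxy arene via its quinone), then C2–C1′, then O1–C2 and C2–C3 of an achiral chromone, then C4–C4a.
Ring order: ring A is bought, ring C is closed on it as flat 3,5,7-trimethoxychromone, ring B is joined last.
Feature used: C2 is the β-carbon of the C2=C3–C4=O enone of ring C and holds ring B by one single bond, so an aryl-rhodium adds there; the ligand sets C2, protonation sets C3.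
Thus no carbinol is inverted, no ring is closed on chiral material, and no auxiliary or protection step is needed.

Key step: step 5

Assumption: the (S,S) antipode of the diene ligand is taken, by analogy with its sense of induction on cyclohex-2-enone, to deliver the aryl group to the face of C2 that gives 2R; if the 3-methoxy group reverses the sense, the (R,R) ligand is used.

Step 1
Reactants: 1 1,3,5-trimethoxybenzene; 2 methoxyacetyl chloride
Product: 3 2-methoxy-1-(2,4,6-trimethoxyphenyl)ethan-1-one
Conditions: AlCl3 (1.1 equiv), CH2Cl2, −10 to 0 °C; then ice-cold 1 M HCl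
Reagents that add atoms: none
Why: Friedel–Crafts acylation of a threefold-symmetric, strongly activated arene, so only one monoketone can form (this is the C4–C4a bond of the target), and the acyl group then deactivates the ring against a second acylation.

Step 2
Reactants: 3 2-methoxy-1-(2,4,6-trimethoxyphenyl)ethan-1-one
Product: 5 1-(2-hydroxy-4,6-dimethoxyphenyl)-2-methoxyethan-1-one, via aryloxydichloroborane chelate 4 (not isolated)
Conditions: BCl3 (1.1 equiv), CH2Cl2, −78 to −20 °C; then H2O
Reagents that add atoms: none
Why: Chelation-directed ether cleavage, in which BCl3 bridges the ketone oxygen and one ortho-methoxy oxygen in a six-membered chelate and chloride removes that methyl group, while the para-methoxy group is not chelated, the second ortho group is spared by the stoichiometry, and the aliphatic α-methoxy group (five-membered chelate, poorer alkoxide leaving group) should react more slowly.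

Step 3
Reactants: 5 1-(2-hydroxy-4,6-dimethoxyphenyl)-2-methoxyethan-1-one
Product: 7 3,5,7-trimethoxy-4H-chromen-4-one, via enaminone 6 (not isolated)
Conditions: Me2NCH(OMe)2 (2.5 equiv), toluene, 100 °C; then AcOH, 80 °C
Reagents that add atoms: N,N-dimethylformamide dimethyl acetal, COC(OC)N(C)C
Why: Standard chromone closure from a 2-hydroxyaryl ketone: the formamide acetal condenses at the methoxy-bearing CH2 (the only enolisable position) to enaminone 6, and the phenol then attacks its β-carbon in a 6-endo-trig addition–elimination with loss of dimethylamine, which forms O1–C2 and C2–C3 on achiral material.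

Step 4
Reactants: 8 1-bromo-2,4,5-trimethoxybenzene
Product: 11 (2,4,5-trimethoxyphenyl)boronic acid, via aryllithium 9 (not isolated), via lithium aryltriisopropoxyborate 10 (not isolated)
Conditions: n-BuLi (1.05 equiv), THF, −78 °C; B(OiPr)3 (1.3 equiv), −78 °C to rt; then 1 M HCl to pH 5, 0 °C
Reagents that add atoms: triisopropyl borate, CC(C)OB(OC(C)C)OC(C)C; water, O
Why: Bromine–lithium exchange at −78 °C is faster than any ortho-lithiation and fixes boron at the carbon that will become C1′, and ate complex 10 is hydrolysed cold and only weakly acidic to limit protodeboronation of this electron-rich boronic acid.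

Step 5
Reactants: 7 3,5,7-trimethoxy-4H-chromen-4-one; 11 (2,4,5-trimethoxyphenyl)boronic acid
Product: 13 (2R,3R)-3,5,7-trimethoxy-2-(2,4,5-trimethoxyphenyl)chroman-4-one, via 2,3-cis epimer 12 (not isolated)
Conditions: [RhCl(C2H4)2]2 (2.5 mol %), (1S,4S)-2,5-diphenylbicyclo[2.2.2]octa-2,5-diene (5.5 mol %), 11 (3 equiv in three portions), K3PO4 (0.5 equiv), toluene/H2O 20:1, 40 °C
Reagents that add atoms: none
Why: Proposed new method: asymmetric rhodium-catalysed 1,4-addition of an arylboronic acid to a chromone that bears a 3-alkoxy group, the closest known reaction type being the conjugate arylation of 3-unsubstituted chromones to 2-arylchroman-4-ones with monovalent rhodium and chiral diene or bisphosphine ligands. The hydroxo-rhodium complex should transmetalate with 11, the aryl-rhodium species should bind the C2=C3 bond of 7 and insert it syn with the aryl group going to C2 (the β-carbon of the C2=C3–C4=O enone), and water should protonate the resulting oxa-π-allyl rhodium enolate and return Rh–OH; the 3-methoxy group is small and sits on the carbon that takes up rhodium, so it should slow insertion but not block it. No ring is closed: the step joins ring B to the preformed ring A/C bicycle through C2–C1′. C2 is set by the ligand, which admits only one face of the flat chromone to the aryl–rhodium bond (the same spatial sense as in (2S)-flavanones, which is 2R here because C3 now outranks C1′); C3 is set on protonation and should end trans because cis epimer 12 equilibrates through the enolate in the phosphate medium to the isomer with both substituents equatorial. The step needs insertion to outrun protodeboronation of the ortho-substituted, electron-rich 11, and needs the enolate to be protonated before it expels the O1 phenoxide; the π-acceptor diene ligand, the portionwise excess of 11, the small amount of water and the weak base are chosen for this.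

Step 6
Reactants: 13 (2R,3R)-3,5,7-trimethoxy-2-(2,4,5-trimethoxyphenyl)chroman-4-one
Product: 15 (2R,3R)-2-(2,5-dihydroxy-4-methoxyphenyl)-3,5,7-trimethoxychroman-4-one (CNP0281794.1), via quinone 14 (not isolated)
Conditions: (NH4)2Ce(NO3)6 (2.2 equiv), MeCN/H2O 2:1, 0 °C, 15 min; then EtOAc, sat. aq Na2S2O4, rt, under argon
Reagents that add atoms: water, O
Why: Oxidative demethylation followed by reduction: tetravalent cerium oxidises ring B, the most electron-rich ring and the only one with two para-related methoxy groups, water adds at C2′ and C5′ and two methanol leave to give 2-alkyl-5-methoxy-1,4-benzoquinone 14 with the 4′-methoxy group kept (ring A carries the acyl group and has no para oxygen pair), and dithionite then reduces 14 to the hydroquinone at neutral pH, so the ketone and the base-sensitive C2 and C3 centres should stay untouched.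

**Compound list**

1 | 1,3,5-trimethoxybenzene | COc1cc(OC)cc(OC)c1 | starting material
2 | methoxyacetyl chloride | COCC(=O)Cl | starting material
3 | 2-methoxy-1-(2,4,6-trimethoxyphenyl)ethan-1-one | COCC(=O)c1c(OC)cc(OC)cc1OC | intermediate
4 | dichloro[3,5-dimethoxy-2-(methoxyacetyl)phenoxy]borane (carbonyl-chelated) | COCC(=O)c1c(OB(Cl)Cl)cc(OC)cc1OC | intermediate (not isolated)
5 | 1-(2-hydroxy-4,6-dimethoxyphenyl)-2-methoxyethan-1-one | COCC(=O)c1c(O)cc(OC)cc1OC | intermediate
6 | (Z)-3-(dimethylamino)-1-(2-hydroxy-4,6-dimethoxyphenyl)-2-methoxyprop-2-en-1-one | CN(C)/C=C(\OC)C(=O)c1c(O)cc(OC)cc1OC | intermediate (not isolated)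
7 | 3,5,7-trimethoxy-4H-chromen-4-one | COc1cc(OC)c2c(c1)occ(OC)c2=O | intermediate
8 | 1-bromo-2,4,5-trimethoxybenzene | COc1cc(OC)c(OC)cc1Br | starting material
9 | (2,4,5-trimethoxyphenyl)lithium | COc1cc(OC)c(OC)cc1[Li] | intermediate (not isolated)
10 | lithium triisopropoxy(2,4,5-trimethoxyphenyl)borate | COc1cc(OC)c(OC)cc1[B-](OC(C)C)(OC(C)C)OC(C)C.[Li+] | intermediate (not isolated)
11 | (2,4,5-trimethoxyphenyl)boronic acid | COc1cc(OC)c(OC)cc1B(O)O | intermediate
12 | (2R,3S)-3,5,7-trimethoxy-2-(2,4,5-trimethoxyphenyl)chroman-4-one (2,3-cis) | COc1cc(OC)c2c(c1)O[C@H](c1cc(OC)c(OC)cc1OC)[C@H](OC)C2=O | intermediate (not isolated)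
13 | (2R,3R)-3,5,7-trimethoxy-2-(2,4,5-trimethoxyphenyl)chroman-4-one (2,3-trans) | COc1cc(OC)c2c(c1)O[C@H](c1cc(OC)c(OC)cc1OC)[C@@H](OC)C2=O | intermediate
14 | 2-methoxy-5-[(2R,3R)-3,5,7-trimethoxy-4-oxochroman-2-yl]cyclohexa-2,5-diene-1,4-dione | COc1cc(OC)c2c(c1)O[C@H](C1=CC(=O)C(OC)=CC1=O)[C@@H](OC)C2=O | intermediate (not isolated)
15 | (2R,3R)-2-(2,5-dihydroxy-4-methoxyphenyl)-3,5,7-trimethoxychroman-4-one (CNP0281794.1) | COc1cc(OC)c2c(c1)O[C@H](c1cc(O)c(OC)cc1O)[C@@H](OC)C2=O | target

**Count**
Total steps: 6. Longest linear sequence: 5 steps (steps 1, 2, 3, 5 and 6); step 4 is a one-step side branch.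

**Steps most likely to fail**

1. Step 5 (proposed new method). Insertion of the aryl–rhodium bond into the trisubstituted, donor-substituted C2=C3 bond may be slower than protodeboronation of 11. The enolate may also expel the O1 phenoxide, opening and reclosing ring C with loss of enantiomeric purity. The fallback uses known chemistry, sets out from ketone 5 and comes back at 13. Claisen–Schmidt condensation of 5 with commercial 2,4,5-trimethoxybenzaldehyde (KOH, EtOH, rt) should give (Z)-1-(2-hydroxy-4,6-dimethoxyphenyl)-2-methoxy-3-(2,4,5-trimethoxyphenyl)prop-2-en-1-one F1. NaOAc in refluxing EtOH should close ring C by intramolecular oxa-Michael addition to racemic trans-3,5,7-trimethoxy-2-(2,4,5-trimethoxyphenyl)chroman-4-one F2. Chromatography on a chiral stationary phase should then separate the (2R,3R) enantiomer, which is 13. This costs half the material and makes step 4 unnecessary.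

2. Step 6. The radical cation of ring B may lose the benzylic C2–H proton or break the C2–O1 bond before water adds, since ring B is in effect a 2,4,5-trimethoxybenzyl ether of the ring A phenol. Water may also add at C4′ and lead to the ortho-quinone. The fallback sets out from chromone 7 and comes back at 15; it carries the two oxygens as acetals and uses no oxidant. Commercial 2-methoxyhydroquinone would be converted (MOMCl, iPr2NEt, CH2Cl2) into 2-methoxy-1,4-bis(methoxymethoxy)benzene F3. Bromination para to the methoxy group (NBS, MeCN, 0 °C) should give 1-bromo-4-methoxy-2,5-bis(methoxymethoxy)benzene F4, and borylation as in step 4 should give [4-methoxy-2,5-bis(methoxymethoxy)phenyl]boronic acid F5. Addition of F5 to 7 under the conditions of step 5 should give (2R,3R)-3,5,7-trimethoxy-2-[4-methoxy-2,5-bis(methoxymethoxy)phenyl]chroman-4-one F6, and HCl in MeOH at rt should free hydroquinone 15.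

3. Step 2. Over-reaction may remove the aliphatic α-methoxy group or a second aryl methyl group. The fallback sets out from acid chloride 2 and comes back at 5. Acylation of commercial 3,5-dimethoxyphenol with 2 (Et3N, CH2Cl2, 0 °C) should give 3,5-dimethoxyphenyl methoxyacetate F7. A Fries rearrangement (BF3·OEt2, 90 °C; then aqueous work-up) should move the acyl group to the ortho carbon and give 5 without any demethylation.

**Further compounds**

F1 | step 5 | (Z)-1-(2-hydroxy-4,6-dimethoxyphenyl)-2-methoxy-3-(2,4,5-trimethoxyphenyl)prop-2-en-1-one | COc1cc(O)c(C(=O)/C(OC)=C/c2cc(OC)c(OC)cc2OC)c(OC)c1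
F2 | step 5 | racemic trans-3,5,7-trimethoxy-2-(2,4,5-trimethoxyphenyl)chroman-4-one (both enantiomers) | COc1cc(OC)c2c(c1)O[C@H](c1cc(OC)c(OC)cc1OC)[C@@H](OC)C2=O.COc1cc(OC)c2c(c1)O[C@@H](c1cc(OC)c(OC)cc1OC)[C@H](OC)C2=O
F3 | step 6 | 2-methoxy-1,4-bis(methoxymethoxy)benzene | COCOc1ccc(OCOC)c(OC)c1
F4 | step 6 | 1-bromo-4-methoxy-2,5-bis(methoxymethoxy)benzene | COCOc1cc(OC)c(OCOC)cc1Br
F5 | step 6 | [4-methoxy-2,5-bis(methoxymethoxy)phenyl]boronic acid | COCOc1cc(OC)c(OCOC)cc1B(O)O
F6 | step 6 | (2R,3R)-3,5,7-trimethoxy-2-[4-methoxy-2,5-bis(methoxymethoxy)phenyl]chroman-4-one | COc1cc(OC)c2c(c1)O[C@H](c1cc(OCOC)c(OC)cc1OCOC)[C@@H](OC)C2=O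
F7 | step 2 | 3,5-dimethoxyphenyl methoxyacetate | COCC(=O)Oc1cc(OC)cc(OC)c1
A1 | direct plan | (R)-4-benzyl-3-[(2R,3S)-3-[2,5-bis(benzyloxy)-4-methoxyphenyl]-3-hydroxy-2-methoxypropanoyl]oxazolidin-2-one | O[C@@H](c1cc(OCc2ccccc2)c(OC)cc1OCc1ccccc1)[C@@H](OC)C(=O)N1[C@H](Cc2ccccc2)COC1=O
A2 | direct plan | (2R,3R)-3-[2,5-bis(benzyloxy)-4-methoxyphenyl]-3-(3,5-dimethoxyphenoxy)-2-methoxypropanoic acid | COc1cc(OC)cc(c1)O[C@H](c1cc(OCc2ccccc2)c(OC)cc1OCc1ccccc1)[C@@H](OC)C(=O)O
A3 | direct plan | (2R,3R)-2-[2,5-bis(benzyloxy)-4-methoxyphenyl]-3,5,7-trimethoxychroman-4-one | COc1cc(OC)c2c(c1)O[C@H](c1cc(OCc3ccccc3)c(OC)cc1OCc1ccccc1)[C@@H](OC)C2=O
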